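The gamma flask cannot have stopped for want of starting material, since 42.6 % of it still stands at 300 min while product has stopped rising. This is the flask asked about, followed so far.

all flasks: starting material 0.064 M; partner 0.0512 M; free catalyst 1.3 mM

| run | protic impurity | remark | time |
|---|---|---|---|
| gamma | 6.4 mM | the very flask that is asked about, followed so far |  |
| flask | 6.40 mM |  | 8.0 h |

gamma run (percent of the starting material charged)

| time / min | product / % | starting material / % |
|---|---|---|
| 15.0 | 38.9 | 48.8 |
| 40.0 | 44.8 | 42.8 |
| 80.0 | 45.5 | 43.0 |
| 120 | 46.0 | 42.0 |
| 180 | 45.1 | 43.2 |
| 240 | 46.0 | 43.4 |
| 300 | 44.6 | 42.6 |

(scatter of a reading: 0.5 percentage points)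

- removed product is counted in
- on the list of suspects stand: starting material + free catalyst -> catalyst intermediate A; partner + catalyst intermediate A <-> catalyst intermediate B; catalyst intermediate B <-> catalyst intermediate C; catalyst intermediate C -> by-product + catalyst intermediate D; catalyst intermediate D -> free catalyst + product; starting material + protic impurity -> quenched substrate; partner -> decomposed reagent
- additions bring no volume worth counting

- dawn: at 8.0 h take out 90 % of the product then present, then wait 8.0 h
- spring: at 8.0 h add partner, 100 % of the amount charged, then wait 8.0 h
- dusk: at 8.0 h add free catalyst, 100 % of the amount charged, then wait 8.0 h
- winter: change nothing and wait 8.0 h more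

- product, in percent of the starting material first charged, at 8.0 h
- the option that brings most further product ("none" if no option brings more than 2 percentage points) (dawn / spring / dusk / winter / none)
- product present, with what was taken out counted in, in percent of the starting material first charged, after dawn
- product present, with what was taken out counted in, in percent of the starting material first charged, after spring

The gamma readings form a ladder of rates. On the first rung, the first 15.0 min make product at 1.66 mM min⁻¹ on average, which is one catalyst turnover in 0.783 min. On the next rung, up to 40.0 min, the rate is 0.151 mM min⁻¹, ten times slower. On the last rung product reads 44.8 % and then 44.6 % at 300 min, a change inside the scatter of 0.5 percentage points, so this reckoning sets the gamma flask at 8.0 h at the plateau means: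

product 45.3 %, starting material 42.8 %

Partner was charged at 80.0 % of the starting material, more than the plateau, so this reckoning supposes that the partner beyond the product went to decomposed reagent, and it takes partner as the limiting reagent. Product formed per partner charged comes to

[product] / [partner] = 56.7 %

and this is the partner yield. This reckoning lets a second dose add product at the same yield, up to a room that it takes as the starting material present plus the whole catalyst charge held as catalyst intermediate A:

dose: 45.3 %; room: 44.9 %

The reckoned dose exceeds the reckoned room, so this reckoning puts spring at 90.2 %.

The forecast gives 45.3 % now, spring as best, 45.3 % after dawn and 82 % after spring, the last lower than this reckoning, on the ground that “Efficiency falls as starting material runs out”.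

The flask gives 45.0 % at 8.0 h, spring as best with 45 points more, 45.0 % after dawn and 89.6 % after spring, which lies 7.6 points above the forecast.

    starting material + free catalyst → catalyst intermediate A (k = 11000 M⁻¹ min⁻¹)
    partner + catalyst intermediate A ⇌ catalyst intermediate B (K = 320 M⁻¹, k = 296 M⁻¹ min⁻¹)
    catalyst intermediate B ⇌ catalyst intermediate C (K = 1.21, k = 8.54 min⁻¹)
    catalyst intermediate C → by-product + catalyst intermediate D (k = 180 min⁻¹)
    catalyst intermediate D → free catalyst + product (k = 2.32 min⁻¹)
    starting material + protic impurity → quenched substrate (k = 11.7 M⁻¹ min⁻¹)
    partner → decomposed reagent (k = 0.0641 min⁻¹)

Catalyst intermediate D released half of its product of the run by 7.66 min, and by 48.0 min the flask held 0 % of its partner charge, with >99.9 % of the catalyst charged standing as catalyst intermediate A (the resting state) beside 43.0 % of starting material. The spring dose then returned a partner yield of 55.8 %, against the 56.7 % read from the gamma readings. For a neighbour flask charged with 0.013 M of partner, 56.7 % gives 11.5 % of product, and that neighbour flask holds 15.1 %, a partner yield of 74.5 %.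

(All runs were computed with constants of no real substance; noise was put on by code.)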